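Target 13 is (2R,3S,3aS)-3a-allyl-5-methoxy-3-methyl-2-(3,4,5-trimethoxyphenyl)-3,3a-dihydro-1-benzofuran-6(2H)-one. The route is a seven-step linear sequence whose last step is a face-selective oxidative dearomative allylation of a cis-dihydrobenzofuranol.

## The problem

- **Rings.** Compound 13 has a dihydrofuran ring (O1, C2, C3, C3a, C7a) fused along C3a–C7a to a cross-conjugated cyclohexadienone. In the carbocycle, C7a=C7–C6=O is a vinylogous ester and C4=C5(OMe) is an α-methoxy enone.
- **Quaternary carbon.** The fusion carbon C3a is an all-carbon quaternary stereocentre bearing the allyl group. It is the only atom that keeps the carbocycle from being a 1,2,4-trioxygenated benzene, so no simple building block contains this ring.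
- **Stereocentres.** C2 (R), C3 (S) and C3a (S) are contiguous. The aryl group on C2 and the methyl group on C3 are cis, which is the less stable arrangement, and the allyl group on C3a is trans to both. C2 and C3 can control C3a because both substituents shield the same face; the reverse control is not available.
- **Feature that enables the key step.** H-2, H-3 and the allyl CH2 on C3a all lie on one face of the oxygen ring. The target is therefore a flat 2-aryl-3-methylbenzofuran-6-ol to which H2 (across C2=C3) and an allyl group (at C3a) have been added from the same face. C3a is para to the C6 oxygen and vinylogous through C4 to the methoxy-bearing C5, so two-electron oxidation of a C6 phenol makes C3a electrophilic.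
- **Sensitivities.** C2–O1 is a benzylic C–O bond whose oxygen is part of a vinylogous ester, so acid can ionise it (epimerisation at C2 or skeletal rearrangement). The allyl group on C3a forms a 1,5-diene with C4=C5 and with C7a=C7, so heat invites [3,3] shifts to C5 or to C7, the latter with aromatisation. The quaternary centre and the dienone should therefore be made last, cold and near neutral.

## Retrosynthesis

**13 ⇒ 9 + 10 (cut C3a–CH2 of the allyl group).** Dienone 13 is the two-electron-oxidised, C-allylated form of phenol 9. Oxidation of 9 through aryloxyiodane 11 gives phenoxonium cation 12, and allyltrimethylsilane 10 is to attack its C3a terminus. This cut is preferred to cutting C3–C3a together with C2–O1, because here C2 and C3 already exist when the quaternary centre is made and both direct the incoming group to the opposite face. Precursor 9 is a stable, flat-ringed arene with two stereocentres and no quaternary carbon. The forward step must choose C3a over C5 and C7, add anti to methyl and aryl, and outrun loss of H-3 and ionisation of C2–O1.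

**9 ⇒ 8 ⇒ 7 (remove the silyl group; cut the C2–H and C3–H bonds).** The cis relationship of aryl and methyl is the signature of syn addition of H2 to the C2=C3 bond of benzofuran 7. One enantioface-selective hydrogenation sets both centres of 8 and, through them, later C3a. This is preferred to building the two centres in an open chain and closing the ring, which needs separate control of each centre and a stereospecific C–O closure. Precursor 7 is achiral and planar. The forward step must reduce a tetrasubstituted, electron-rich furan double bond with facial control and leave both benzene rings alone. The silyl ether keeps the phenol masked through steps 3 to 5 and comes off with fluoride without acid.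

**7 ⇒ 6 (cut C2=C3).** The furan double bond is formed by intramolecular reductive coupling of the aryl ketone and the aryl ester of 6. This places methyl on C3 and aryl on C2 without ambiguity, because each carbonyl already carries its group. Cyclodehydration of an aryloxy ketone would give the 3-aryl-2-methyl isomer, and alkyne annulation leaves the regiochemistry to the catalyst.

**6 ⇒ 4 + 5; 4 ⇒ 3; 3 ⇒ 1 + 2 (cut the ester C–O, the O–Si bond, the aryl–acetyl bond).** Ester 6 comes from phenol 4 and acid chloride 5. Phenol 4 is the selectively silylated form of dihydroxy ketone 3, whose chelated 2-hydroxyl is the less reactive. Ketone 3 comes from C-acylation of diol 1 with acetic acid 2 at the only position that is ortho to one hydroxyl and para to the other.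

## Roads not taken

**Alternative 1:** Cut C3–C3a and C2–O1 together (the most obvious plan). Forward, acid ionises quinone monoketal A1 to an allyl-bearing trioxygenated cation, which combines with (Z)-propenylarene A2 in a stepwise cationic [3+2] addition.
- Neither partner has a stereocentre and the electrophile is a free cation, so the product is racemic.
- The cis C2/C3 relationship depends on the Z geometry surviving a benzylic cation that can rotate before O-closure.
- The C3/C3a relationship comes from the approach of two flat partners with no steric bias.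
- The benzylic cation can also close on C7 to give the bridged diketone A3.
- In the chosen plan C2 and C3 are fixed by syn hydrogenation before any cation exists, and they then control C3a.

**Alternative 2:** Cut C3a–allyl but deliver the group by two [3,3] shifts. Forward, the allyl ether of a cis-dihydrobenzofuran-6-ol lacking the C5 methoxy group undergoes Claisen rearrangement to 5-allylphenol A4. Oxidative methoxylation at C5 gives dienone A5, and Cope rearrangement moves the allyl group from C5 to C3a.
- C5 is made stereogenic para to the ring fusion, far from C2 and C3, so both C5 epimers form.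
- The suprafacial Cope shift passes this on as a mixture of 13 and its C3a epimer A6.
- The Claisen step must choose C5 over C7.
- The sequence needs heat on compounds that contain the same 1,5-dienes that make 13 labile.
- It uses three steps where the chosen plan uses one and sets C3a next to its controlling centres.

**Alternative 3:** Cut the carbocycle (C7–C7a and C3a–C4) and keep the oxygen ring as a lactone. Forward, enantioenriched cis lactone A7 is alkenylated and then allylated at the α-carbon, trans to the methyl group, to give A8. The methyl ketone enolate of A8 then attacks the lactone carbonyl (Claisen-type condensation), and the freed benzylic alcohol recloses to the vinylogous ester.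
- The stereochemical logic is sound, but A7 needs its own asymmetric synthesis and the ring construction adds four to five steps.
- The condensation must attack a carbonyl flanked by a quaternary carbon, under strong base and with a benzylic alkoxide as leaving group.
- The α-alkenylation of the lactone enolate has little support.
- The chosen plan takes the carbocycle ready-made from an arene and needs no ring construction.

Key step: step 7

Remark on the chemistry: the sense of induction of the hydrogenation catalyst in step 5 cannot be assigned in advance for a 2-aryl-3-methylbenzofuran. The (S,S) ligand is written on the assumption that it gives (2R,3S); its antipode is used if the sense proves opposite.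

## Route

Step 1
Reactants: 1 4-methoxybenzene-1,3-diol; 2 acetic acid
Product: 3 1-(2,4-dihydroxy-5-methoxyphenyl)ethan-1-one
Conditions: ZnCl2 (1.5 equiv), AcOH (solvent), 130 °C, N2
Reagents that add atoms: none
Why: Nencki (Friedel–Crafts) C-acylation; C6 of 1 is ortho to one hydroxyl and para to the other and is the only doubly activated position not flanked by both, so the acetyl group should enter there.

Step 2
Reactants: 3 1-(2,4-dihydroxy-5-methoxyphenyl)ethan-1-one
Product: 4 1-(2-hydroxy-5-methoxy-4-{[tri(propan-2-yl)silyl]oxy}phenyl)ethan-1-one
Conditions: iPr3SiCl (1.05 equiv), imidazole, DMF, 0 °C to rt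
Reagents that add atoms: chlorotri(propan-2-yl)silane, CC(C)[Si](Cl)(C(C)C)C(C)C
Why: Selective silylation of the more acidic, unchelated 4-hydroxyl; the 2-hydroxyl is held in a hydrogen bond to the ketone and should stay free for step 3.

Step 3
Reactants: 4 1-(2-hydroxy-5-methoxy-4-{[tri(propan-2-yl)silyl]oxy}phenyl)ethan-1-one; 5 3,4,5-trimethoxybenzoyl chloride
Product: 6 2-acetyl-4-methoxy-5-{[tri(propan-2-yl)silyl]oxy}phenyl 3,4,5-trimethoxybenzoate
Conditions: Et3N, DMAP (10 mol %), CH2Cl2, 0 °C to rt
Reagents that add atoms: none
Why: DMAP-catalysed O-acylation of the chelated phenol; it places the ester carbonyl (future C2, with the aryl group) and the ketone carbonyl (future C3, with the methyl group) in the relationship needed for furan closure.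

Step 4
Reactants: 6 2-acetyl-4-methoxy-5-{[tri(propan-2-yl)silyl]oxy}phenyl 3,4,5-trimethoxybenzoate
Product: 7 {[5-methoxy-3-methyl-2-(3,4,5-trimethoxyphenyl)-1-benzofuran-6-yl]oxy}tri(propan-2-yl)silane
Conditions: TiCl3 (4 equiv), Zn dust (8 equiv), DME, reflux
Reagents that add atoms: none
Why: Intramolecular McMurry-type ketone–ester reductive coupling with low-valent titanium; the ketyl adds to the neighbouring ester carbonyl and deoxygenation gives the aromatic furan, with regiochemistry fixed by the substrate.

Step 5
Reactants: 7 {[5-methoxy-3-methyl-2-(3,4,5-trimethoxyphenyl)-1-benzofuran-6-yl]oxy}tri(propan-2-yl)silane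
Product: 8 {[(2R,3S)-5-methoxy-3-methyl-2-(3,4,5-trimethoxyphenyl)-2,3-dihydro-1-benzofuran-6-yl]oxy}tri(propan-2-yl)silane
Conditions: [Ru(cod)(2-methylallyl)2] (5 mol %), (S,S)-SINpEt·HBF4 (1,3-bis[(S)-1-(naphthalen-1-yl)ethyl]-4,5-dihydroimidazolium tetrafluoroborate, 10 mol %), KOtBu (12 mol %), hexane, 70 °C; then 7, H2 (60 bar), hexane/toluene, 40 °C
Reagents that add atoms: none
Why: Homogeneous asymmetric hydrogenation of the benzofuran C2=C3 bond with a chiral ruthenium–NHC catalyst; both hydrogens are delivered to one face, so aryl and methyl end cis, and the catalyst's choice of face sets C2 (R) and C3 (S) together.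

Step 6
Reactants: 8 {[(2R,3S)-5-methoxy-3-methyl-2-(3,4,5-trimethoxyphenyl)-2,3-dihydro-1-benzofuran-6-yl]oxy}tri(propan-2-yl)silane
Product: 9 (2R,3S)-5-methoxy-3-methyl-2-(3,4,5-trimethoxyphenyl)-2,3-dihydro-1-benzofuran-6-ol
Conditions: Bu4NF (1.1 equiv), AcOH (1.1 equiv), THF, 0 °C
Reagents that add atoms: none
Why: Fluoride cleavage of the aryl silyl ether under acetic acid buffering; no acid strong enough to ionise the cis benzylic C2–O1 bond is present, so both stereocentres should be untouched.

Step 7
Reactants: 9 (2R,3S)-5-methoxy-3-methyl-2-(3,4,5-trimethoxyphenyl)-2,3-dihydro-1-benzofuran-6-ol; 10 allyltrimethylsilane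
Product: 13 (2R,3S,3aS)-3a-allyl-5-methoxy-3-methyl-2-(3,4,5-trimethoxyphenyl)-3,3a-dihydro-1-benzofuran-6(2H)-one, via aryloxy-λ3-iodane 11 (not isolated), via phenoxonium cation 12 (not isolated)
Conditions: PhI(OAc)2 (1.1 equiv), allylSiMe3 (5 equiv), (CF3)2CHOH/CH2Cl2, −20 °C, 10 min; then cold aq. NaHCO3
Reagents that add atoms: none
Why: Ligand exchange of phenol 9 on PhI(OAc)2 gives aryloxy-λ3-iodane 11, which in the ionising, non-nucleophilic fluorinated alcohol loses iodobenzene and acetate to give phenoxonium cation 12, with positive charge on C5 (as the O-methyl oxocarbenium), C7 and C3a. Silane 10 attacks C3a, which is para to the C6 oxygen and the vinylogous terminus (through C4) of the oxocarbenium, and the β-silyl cation loses silicon to acetate (Hosomi–Sakurai), leaving C4=C5(OMe), C6=O and C7=C7a–O1 in place, which is 13. The closest known reaction type is the hypervalent-iodine-mediated oxidative Hosomi–Sakurai allylation of para-alkyl phenols to 4-allyl-4-alkylcyclohexa-2,5-dienones in hexafluoroisopropanol; capture of this family of trioxygenated cations by alkenes at the alkyl-bearing terminus is also what acid-induced quinone ketal/propenylarene additions rely on. No ring is closed: the oxygen ring is already present and only C3a changes from sp2 to sp3. The new stereocentre C3a is set by substrate control, since in flat cation 12 the C3 methyl and the C2 aryl group stand on the same face of C3a, so the silane should add from the face of H-2 and H-3 and the allyl group should end trans to methyl (3aS). The step needs regioselectivity for C3a over C5 and C7, which the doubly stabilised product (vinylogous ester plus enol ether) and the absence of a nucleophilic solvent should favour, and it needs C–C bond formation to outrun loss of H-3, for which the silane is used in excess at low temperature. Short contact time, cold bicarbonate work-up and no heating protect the acid-labile C2–O1 bond and the two 1,5-diene units of 13.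

## Compound list

1 | 4-methoxybenzene-1,3-diol | COc1ccc(O)cc1O | starting material
2 | acetic acid | CC(=O)O | starting material
3 | 1-(2,4-dihydroxy-5-methoxyphenyl)ethan-1-one | CC(=O)c1cc(OC)c(O)cc1O | intermediate
4 | 1-(2-hydroxy-5-methoxy-4-{[tri(propan-2-yl)silyl]oxy}phenyl)ethan-1-one | CC(=O)c1cc(OC)c(O[Si](C(C)C)(C(C)C)C(C)C)cc1O | intermediate
5 | 3,4,5-trimethoxybenzoyl chloride | COc1cc(C(=O)Cl)cc(OC)c1OC | starting material
6 | 2-acetyl-4-methoxy-5-{[tri(propan-2-yl)silyl]oxy}phenyl 3,4,5-trimethoxybenzoate | CC(=O)c1cc(OC)c(O[Si](C(C)C)(C(C)C)C(C)C)cc1OC(=O)c1cc(OC)c(OC)c(OC)c1 | intermediate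
7 | {[5-methoxy-3-methyl-2-(3,4,5-trimethoxyphenyl)-1-benzofuran-6-yl]oxy}tri(propan-2-yl)silane | COc1cc2c(C)c(-c3cc(OC)c(OC)c(OC)c3)oc2cc1O[Si](C(C)C)(C(C)C)C(C)C | intermediate
8 | {[(2R,3S)-5-methoxy-3-methyl-2-(3,4,5-trimethoxyphenyl)-2,3-dihydro-1-benzofuran-6-yl]oxy}tri(propan-2-yl)silane | COc1cc2c(cc1O[Si](C(C)C)(C(C)C)C(C)C)O[C@@H](c1cc(OC)c(OC)c(OC)c1)[C@H]2C | intermediate
9 | (2R,3S)-5-methoxy-3-methyl-2-(3,4,5-trimethoxyphenyl)-2,3-dihydro-1-benzofuran-6-ol | COc1cc2c(cc1O)O[C@@H](c1cc(OC)c(OC)c(OC)c1)[C@H]2C | intermediate
10 | allyltrimethylsilane | C=CC[Si](C)(C)C | starting material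
11 | {[(2R,3S)-5-methoxy-3-methyl-2-(3,4,5-trimethoxyphenyl)-2,3-dihydro-1-benzofuran-6-yl]oxy}(phenyl)-λ3-iodanyl acetate | COc1cc2c(cc1OI(OC(C)=O)c1ccccc1)O[C@@H](c1cc(OC)c(OC)c(OC)c1)[C@H]2C | intermediate
12 | phenoxonium cation of 9, drawn as the C5 O-methyl oxocarbenium of (2R,3S)-3-methyl-6-oxo-2-(3,4,5-trimethoxyphenyl)-2,3-dihydrobenzofuran | C[O+]=C1C=C2C(=CC1=O)O[C@@H](c1cc(OC)c(OC)c(OC)c1)[C@H]2C | intermediate
13 | (2R,3S,3aS)-3a-allyl-5-methoxy-3-methyl-2-(3,4,5-trimethoxyphenyl)-3,3a-dihydro-1-benzofuran-6(2H)-one | C=CC[C@]12C=C(OC)C(=O)C=C1O[C@@H](c1cc(OC)c(OC)c(OC)c1)[C@H]2C | target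

## Step count and risks

Total step count: 7. Longest linear sequence: 7 steps (from 1; compounds 2, 5 and 10 enter as purchased).

**Step 7 (key step).** The most likely failure is diversion of cation 12 before the C–C bond forms. It can lose H-3, which after tautomerisation returns an aromatic benzofuranol, or be captured at C5 next to the methoxy group, because C3a is the most hindered of the three electrophilic positions. Acid-promoted ionisation of C2–O1 in the fluorinated medium is a lesser risk; facial leakage is not expected.
Fallback: separate the oxidation from the C–C bond formation. Setting out from 9, PhI(OAc)2 in methanol at −10 °C should give the quinone monoketal (2R,3S)-5,5-dimethoxy-3-methyl-2-(3,4,5-trimethoxyphenyl)-2,3-dihydro-1-benzofuran-6(5H)-one F1, which is isolated free of acid and used at once. F1 is then ionised with catalytic Me3SiOTf in CH2Cl2 at −78 °C with silane 10 already present. Cation 12 then forms in an aprotic medium without acetic acid and at a temperature where bimolecular capture should beat proton loss; the sequence comes back to the route at 13.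

**Step 5.** The most likely failure is sluggish reduction of a tetrasubstituted, electron-rich furan double bond, or weak discrimination between faces because the catalyst must tell a methyl-bearing from an aryl-bearing carbon. Forcing the pressure or temperature risks reduction of a benzene ring.
Fallback: replace asymmetric catalysis by syn hydrogenation and resolution. Setting out from 7, H2 (5 bar) over Pd/C (10 wt % Pd on carbon) in ethyl acetate should give the racemic cis silyl ether F2. Bu4NF/AcOH gives the racemic cis phenol F3. Preparative chromatography on a chiral stationary phase separates 9 from its (2S,3R) enantiomer F4; the sequence comes back to the route at 9.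

**Step 4.** The most likely failure is reductive cleavage of the aryl ester C–O bond (returning 4) or loss of the silyl ether under the Lewis-acidic titanium chlorides at reflux, in competition with ketyl addition to the ester.
Fallback: avoid low-valent titanium and close the furan by an intramolecular Wittig reaction. Setting out from 4, NaBH4 in methanol gives the benzylic alcohol 2-(1-hydroxyethyl)-4-methoxy-5-{[tri(propan-2-yl)silyl]oxy}phenol F5. PPh3·HBr in acetonitrile converts it, through the ortho-quinone methide, into the phosphonium salt [1-(2-hydroxy-5-methoxy-4-{[tri(propan-2-yl)silyl]oxy}phenyl)ethyl]triphenylphosphonium bromide F6. Treatment of F6 with acid chloride 5 and Et3N in refluxing toluene should acylate the phenol, form the ylide and close onto the ester carbonyl; the sequence comes back to the route at 7.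

## Further compounds

F1 | step 7 | (2R,3S)-5,5-dimethoxy-3-methyl-2-(3,4,5-trimethoxyphenyl)-2,3-dihydro-1-benzofuran-6(5H)-one | COC1(OC)C=C2C(=CC1=O)O[C@@H](c1cc(OC)c(OC)c(OC)c1)[C@H]2C
F2 | step 5 | racemic cis-{[5-methoxy-3-methyl-2-(3,4,5-trimethoxyphenyl)-2,3-dihydro-1-benzofuran-6-yl]oxy}tri(propan-2-yl)silane (both enantiomers) | COc1cc2c(cc1O[Si](C(C)C)(C(C)C)C(C)C)O[C@@H](c1cc(OC)c(OC)c(OC)c1)[C@H]2C.COc1cc2c(cc1O[Si](C(C)C)(C(C)C)C(C)C)O[C@H](c1cc(OC)c(OC)c(OC)c1)[C@@H]2C
F3 | step 5 | racemic cis-5-methoxy-3-methyl-2-(3,4,5-trimethoxyphenyl)-2,3-dihydro-1-benzofuran-6-ol (both enantiomers) | COc1cc2c(cc1O)O[C@@H](c1cc(OC)c(OC)c(OC)c1)[C@H]2C.COc1cc2c(cc1O)O[C@H](c1cc(OC)c(OC)c(OC)c1)[C@@H]2C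
F4 | step 5 | (2S,3R)-5-methoxy-3-methyl-2-(3,4,5-trimethoxyphenyl)-2,3-dihydro-1-benzofuran-6-ol (unwanted enantiomer) | COc1cc2c(cc1O)O[C@H](c1cc(OC)c(OC)c(OC)c1)[C@@H]2C
F5 | step 4 | 2-(1-hydroxyethyl)-4-methoxy-5-{[tri(propan-2-yl)silyl]oxy}phenol (racemic at the carbinol carbon) | CC(O)c1cc(OC)c(O[Si](C(C)C)(C(C)C)C(C)C)cc1O
F6 | step 4 | [1-(2-hydroxy-5-methoxy-4-{[tri(propan-2-yl)silyl]oxy}phenyl)ethyl]triphenylphosphonium bromide (racemic) | CC(c1cc(OC)c(O[Si](C(C)C)(C(C)C)C(C)C)cc1O)[P+](c1ccccc1)(c1ccccc1)c1ccccc1.[Br-]
A1 | alternative 1 | 2-allyl-4,4,5-trimethoxycyclohexa-2,5-dien-1-one | C=CCC1=CC(OC)(OC)C(OC)=CC1=O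
A2 | alternative 1 | (Z)-1,2,3-trimethoxy-5-(prop-1-en-1-yl)benzene | C/C=C\c1cc(OC)c(OC)c(OC)c1
A3 | alternative 1 | 5-allyl-3-methoxy-6-methyl-7-(3,4,5-trimethoxyphenyl)bicyclo[3.2.1]oct-3-ene-2,8-dione (racemic, relative configuration not controlled) | C=CCC12C=C(OC)C(=O)C(C2=O)C(c2cc(OC)c(OC)c(OC)c2)C1C
A4 | alternative 2 | (2R,3S)-5-allyl-3-methyl-2-(3,4,5-trimethoxyphenyl)-2,3-dihydro-1-benzofuran-6-ol | C=CCc1cc2c(cc1O)O[C@@H](c1cc(OC)c(OC)c(OC)c1)[C@H]2C
A5 | alternative 2 | (2R,3S)-5-allyl-5-methoxy-3-methyl-2-(3,4,5-trimethoxyphenyl)-2,3-dihydro-1-benzofuran-6(5H)-one (both C5 epimers) | C=CCC1(OC)C=C2C(=CC1=O)O[C@@H](c1cc(OC)c(OC)c(OC)c1)[C@H]2C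
A6 | alternative 2 | (2R,3S,3aR)-3a-allyl-5-methoxy-3-methyl-2-(3,4,5-trimethoxyphenyl)-3,3a-dihydro-1-benzofuran-6(2H)-one (C3a epimer of 13) | C=CC[C@@]12C=C(OC)C(=O)C=C1O[C@@H](c1cc(OC)c(OC)c(OC)c1)[C@H]2C
A7 | alternative 3 | (4S,5R)-4-methyl-5-(3,4,5-trimethoxyphenyl)oxolan-2-one | O=C1O[C@@H](c2cc(OC)c(OC)c(OC)c2)[C@@H](C)C1
A8 | alternative 3 | (4S,5R)-3-allyl-3-[(1E)-2-methoxy-3-oxobut-1-en-1-yl]-4-methyl-5-(3,4,5-trimethoxyphenyl)oxolan-2-one (allyl trans to the C4 methyl) | C=CC[C@]1(/C=C(OC)\C(C)=O)C(=O)O[C@@H](c2cc(OC)c(OC)c(OC)c2)[C@H]1C
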